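**Retrosynthetic overview**

1. The target is (−)-epicatechin-(4β→8)-(+)-taxifolin, which is the lower-unit 4-oxo derivative of procyanidin B1. The key disconnection is therefore the lower-unit C4=O bond, made by a site-selective benzylic C–H oxygenation of octa-O-benzylprocyanidin B1, followed only by global hydrogenolysis.
2. The interflavan C4–C8 bond comes from a TMSOTf Friedel–Crafts union of a 4β-alkoxy tetra-O-benzylepicatechin (made by DDQ C4–H etherification) with tetra-O-benzylcatechin. The carbonyl is installed after this coupling so that the nucleophile is the electron-rich catechin ring A, which attacks reliably at C8.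
3. Both monomers come from one-step phenol benzylation of (−)-epicatechin and (+)-catechin.
4. No ring is built: rings A, B and C of both units come intact from the chiral pool. The only new stereocentre is the interflavan C4, set by substrate control.

Assumption: (−)-epicatechin and (+)-catechin of natural configuration are taken as cheap commercial materials; carbinol 9 is drawn as its 4β epimer, but either epimer gives ketone 10.

**Route**

Step 1
Reactants: 1 (−)-epicatechin; 2 benzyl bromide
Product: 3 tetra-O-benzyl-(−)-epicatechin (5,7,3',4'-benzyl ethers; 2R,3R; free 3-OH)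
Conditions: BnBr (4.4 equiv), K2CO3 (5 equiv), degassed DMF, 0 °C to rt, N2, dark
Reagents that add atoms: benzyl bromide, BrCc1ccccc1
Why: Williamson ether synthesis in which carbonate deprotonates only the four phenols, not the secondary 3-OH, so both existing stereocentres are carried through unchanged.

Step 2
Reactants: 3 tetra-O-benzyl-(−)-epicatechin; 4 2-ethoxyethanol
Product: 5 (2R,3R,4S)-4-(2-ethoxyethoxy)-tetra-O-benzylepicatechin (4β ether; 3,4-trans)
Conditions: DDQ (2 equiv), 2-ethoxyethanol (4 equiv), CH2Cl2, rt, 2 h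
Reagents that add atoms: 2-ethoxyethanol, CCOCCO
Why: DDQ oxidative benzylic C–H etherification, in which hydride abstraction at C4 gives a cation stabilised by the 5,7-dibenzyloxy ring A and the alcohol adds on the β face anti to the 2-aryl and 3-OH groups (this C4 configuration is lost again in step 4).

Step 3
Reactants: 6 (+)-catechin; 2 benzyl bromide
Product: 7 tetra-O-benzyl-(+)-catechin (5,7,3',4'-benzyl ethers; 2R,3S; free 3-OH)
Conditions: BnBr (4.4 equiv), K2CO3 (5 equiv), degassed DMF, 0 °C to rt, N2
Reagents that add atoms: benzyl bromide, BrCc1ccccc1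
Why: Williamson ether synthesis selective for the phenols, leaving the 2,3-trans stereocentres untouched.

Step 4
Reactants: 5 (2R,3R,4S)-4-(2-ethoxyethoxy)-tetra-O-benzylepicatechin; 7 tetra-O-benzyl-(+)-catechin (4 equiv, excess recovered)
Product: 8 octa-O-benzylprocyanidin B1 (tetra-O-benzylepicatechin-(4β→8)-tetra-O-benzylcatechin; upper unit 2R,3R,4R; lower unit 2R,3S)
Conditions: TMSOTf (0.5 equiv), CH2Cl2, −78 °C, 10 min; Et3N quench
Reagents that add atoms: none
Why: Friedel–Crafts alkylation through the flavan-4-yl cation, which attacks C8 of 7 (C6 is shielded by two benzyloxy groups, and excess 7 suppresses oligomers) on the β face anti to the 2-aryl and 3-OH groups, setting the interflavan centre as 4R (3,4-trans).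

Step 5
Reactants: 8 octa-O-benzylprocyanidin B1
Product: 10 octa-O-benzyl-(−)-epicatechin-(4β→8)-(+)-taxifolin (upper unit 2R,3R,4R; lower unit 2R,3R 4-ketone), via lower-unit C4 carbinol 9 (not isolated)
Conditions: DDQ (2.6 equiv, two portions), CH2Cl2/H2O 18:1, 0.02 M, 0 °C to rt
Reagents that add atoms: water, O
Why: Proposed new method: site-selective oxidation of the terminal-unit C4 methylene of a perbenzylated 4→8 procyanidin dimer directly to the ketone with DDQ and water — DDQ abstracts the pseudo-axial benzylic hydride of the unhindered lower C4H2 (cation stabilised by the lower 5,7-dibenzyloxy ring A), water captures the cation to give carbinol 9, whose epimers equilibrate through the same cation under the acidic DDQH2, and a second hydride abstraction from the more hydridic carbinol C–H gives the aryl ketone, which deactivates that ring and stops the sequence; the competing interflavan C4–H is tertiary, buried between three ortho oxygen substituents and would give a cation with severe allylic strain, the two C3 carbinols are not benzylic, and the lower C2 and C3 centres are untouched (the 2,3-trans dihydroflavonol is also the thermodynamic isomer); the closest known reaction type is the DDQ-mediated C4 benzylic C–H hydroxylation or alkoxylation of monomeric benzylated flavan-3-ols combined with DDQ oxidation of electron-rich benzylic alcohols.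

Step 6
Reactants: 10 octa-O-benzyl-(−)-epicatechin-(4β→8)-(+)-taxifolin
Product: 11 (−)-epicatechin-(4β→8)-(+)-taxifolin (target; upper unit 2R,3R,4R; lower unit 2R,3R)
Conditions: H2 (1 atm), Pd(OH)2/C, THF/MeOH/H2O 20:1:1, rt
Reagents that add atoms: none
Why: Catalytic hydrogenolysis of the eight aryl benzyl ethers, under which the chelated vinylogous-ester ketone, the diarylmethine interflavan bond and all five stereocentres are left intact.

**Compound list**

1 | (−)-epicatechin, (2R,3R) | C1c2c(O)cc(O)cc2O[C@H](c2ccc(O)c(O)c2)[C@@H]1O | starting material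
2 | benzyl bromide | BrCc1ccccc1 | starting material
3 | 5,7,3',4'-tetra-O-benzyl-(−)-epicatechin, (2R,3R) | C1c2c(OCc3ccccc3)cc(OCc3ccccc3)cc2O[C@H](c2ccc(OCc3ccccc3)c(OCc3ccccc3)c2)[C@@H]1O | intermediate
4 | 2-ethoxyethanol | CCOCCO | starting material
5 | (2R,3R,4S)-5,7-bis(benzyloxy)-2-[3,4-bis(benzyloxy)phenyl]-4-(2-ethoxyethoxy)chroman-3-ol (4β ether) | CCOCCO[C@H]1c2c(OCc3ccccc3)cc(OCc3ccccc3)cc2O[C@H](c2ccc(OCc3ccccc3)c(OCc3ccccc3)c2)[C@@H]1O | intermediate
6 | (+)-catechin, (2R,3S) | C1c2c(O)cc(O)cc2O[C@H](c2ccc(O)c(O)c2)[C@H]1O | starting material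
7 | 5,7,3',4'-tetra-O-benzyl-(+)-catechin, (2R,3S) | C1c2c(OCc3ccccc3)cc(OCc3ccccc3)cc2O[C@H](c2ccc(OCc3ccccc3)c(OCc3ccccc3)c2)[C@H]1O | intermediate
8 | octa-O-benzylprocyanidin B1; upper unit (2R,3R,4R), lower unit (2R,3S), 4β→8 | C1c2c(OCc3ccccc3)cc(OCc3ccccc3)c([C@H]3c4c(OCc5ccccc5)cc(OCc5ccccc5)cc4O[C@H](c4ccc(OCc5ccccc5)c(OCc5ccccc5)c4)[C@@H]3O)c2O[C@H](c2ccc(OCc3ccccc3)c(OCc3ccccc3)c2)[C@H]1O | intermediate
9 | lower-unit 4β-hydroxy derivative of 8; lower unit (2R,3S,4S)-3,4-diol, upper unit (2R,3R,4R) | O[C@H]1c2c(OCc3ccccc3)cc(OCc3ccccc3)c([C@H]3c4c(OCc5ccccc5)cc(OCc5ccccc5)cc4O[C@H](c4ccc(OCc5ccccc5)c(OCc5ccccc5)c4)[C@@H]3O)c2O[C@H](c2ccc(OCc3ccccc3)c(OCc3ccccc3)c2)[C@H]1O | intermediate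
10 | octa-O-benzyl-(−)-epicatechin-(4β→8)-(+)-taxifolin; upper unit (2R,3R,4R), lower unit (2R,3R) 4-ketone | O=C1c2c(OCc3ccccc3)cc(OCc3ccccc3)c([C@H]3c4c(OCc5ccccc5)cc(OCc5ccccc5)cc4O[C@H](c4ccc(OCc5ccccc5)c(OCc5ccccc5)c4)[C@@H]3O)c2O[C@H](c2ccc(OCc3ccccc3)c(OCc3ccccc3)c2)[C@H]1O | intermediate
11 | (2R,3R)-2-(3,4-dihydroxyphenyl)-8-[(2R,3R,4R)-2-(3,4-dihydroxyphenyl)-3,5,7-trihydroxychroman-4-yl]-3,5,7-trihydroxychroman-4-one | O=C1c2c(O)cc(O)c([C@H]3c4c(O)cc(O)cc4O[C@H](c4ccc(O)c(O)c4)[C@@H]3O)c2O[C@H](c2ccc(O)c(O)c2)[C@H]1O | target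

**Step count and risks**

Total steps: 6. Longest linear sequence: 5 (steps 1, 2, 4, 5, 6; step 3 is a one-step side branch).

The three steps most likely to fail:

Step 5 (proposed new oxygenation; risks are attack at the interflavan C4–H, intermolecular Friedel–Crafts trapping of the cation, or stalling at carbinol 9). The fallback moves the oxygenation to the monomer, where each operation is of an established type, and sets out from 7. DDQ in wet CH2Cl2 converts 7 into (2R,3S,4S)-5,7,3',4'-tetra-O-benzylflavan-3,4-diol F1. Activated MnO2 in CH2Cl2 then oxidises only the benzylic carbinol to give 5,7,3',4'-tetra-O-benzyl-(+)-taxifolin F2. TMSOTf-promoted Friedel–Crafts coupling of F2 (excess) with electrophile 5 in CH2Cl2 at −40 to 0 °C attacks C8 (C6 lies between two benzyloxy groups) on the β face and comes back to the route at 10, ready for step 6. The price is one more step and a less nucleophilic ring A.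

Step 4 (interflavan coupling; risks are oligomerisation through the free C6 and C8 of the upper unit and the need for a large excess of 7). The fallback changes from oxophilic ionisation of an ether to thiophilic activation of a thioether and sets out from 5. Treatment of 5 with 1,3-benzothiazole-2-thiol and AlMe3 in CH2Cl2 gives (2R,3S,4S)-4-(1,3-benzothiazol-2-ylsulfanyl)-5,7,3',4'-tetra-O-benzylepicatechin F3. AgBF4 in THF/CH2Cl2 at 0 °C ionises only the C–S bond in the presence of near-stoichiometric 7; the product carries no such leaving group, so chain growth is limited, and the fallback comes back to the route at 8.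

Step 1 (benzylation of base-sensitive epicatechin; risks are C-benzylation at C6 or C8 and C2 epimerisation). The fallback reaches 3 by C3 inversion in the more robust catechin series and sets out from 7. Dess–Martin periodinane in wet CH2Cl2 oxidises 7 to (2R)-5,7,3',4'-tetra-O-benzylflavan-3-one F4. LiBH(s-Bu)3 with LiBr in THF at −78 °C delivers hydride anti to the 2-aryl group to give the 2,3-cis alcohol, coming back to the route at 3 and removing (−)-epicatechin as a starting material.

**Further compounds**

F1 | step 5 | (2R,3S,4S)-5,7-bis(benzyloxy)-2-[3,4-bis(benzyloxy)phenyl]chroman-3,4-diol | O[C@H]1c2c(OCc3ccccc3)cc(OCc3ccccc3)cc2O[C@H](c2ccc(OCc3ccccc3)c(OCc3ccccc3)c2)[C@H]1O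
F2 | step 5 | 5,7,3',4'-tetra-O-benzyl-(+)-taxifolin, (2R,3R) | O=C1c2c(OCc3ccccc3)cc(OCc3ccccc3)cc2O[C@H](c2ccc(OCc3ccccc3)c(OCc3ccccc3)c2)[C@H]1O
F3 | step 4 | (2R,3S,4S)-4-(1,3-benzothiazol-2-ylsulfanyl)-5,7-bis(benzyloxy)-2-[3,4-bis(benzyloxy)phenyl]chroman-3-ol | c1ccc2sc(S[C@H]3c4c(OCc5ccccc5)cc(OCc5ccccc5)cc4O[C@H](c4ccc(OCc5ccccc5)c(OCc5ccccc5)c4)[C@@H]3O)nc2c1
F4 | step 1 | (2R)-5,7-bis(benzyloxy)-2-[3,4-bis(benzyloxy)phenyl]chroman-3-one | C1c2c(OCc3ccccc3)cc(OCc3ccccc3)cc2O[C@H](c2ccc(OCc3ccccc3)c(OCc3ccccc3)c2)C1=O
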